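Numbering: ring C1–C9 (C1 carries the side chain, C2 the hydroxyl, C8 and C9 the formyl carbons C19 and C10); C11 is the side-chain CH, C18 its CH2OAc carbon. The route rests on disconnecting C8–C9. C10 and the oxygen on C18 stand 1,5 across C9–C1–C11, so a six-membered lactone between them carries all three stereocentres and leaves C9 as its only acidic carbon. Palladium-catalysed union of this lactone enolate with the C8 alkenyl iodide closes the nine-membered ring (C1–C9), trans-fused to the lactone, and creates C9 in one operation. The precursor is a 4,5-cis-disubstituted δ-lactone with a (3E,6Z)-iododiene chain, C2–OTBS and C19 as dimethyl acetal.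

Key step: step 15

Remark 1 (assumption): the target is made in the open form drawn (C2–OH, C10 and C19 aldehydes); equilibration with a five-membered C2–O–C10 lactol is a property of the compound itself and is not addressed.
Remark 2 (design of the ring-closure substrate): C19 is taken through the ring closure as a dimethyl acetal and not as a protected primary alcohol. A C19 hydroxyl set free next to the C10 aldehyde would close to a five-membered lactol and would need a late oxidation; with the acetal the last step is a hydrolysis. The carbon skeleton, the lactone, the iodide and the C2 silyl ether of the ring-closure substrate and of its product are otherwise standard, and their configuration at C1, C2 and C11 and both alkene geometries were checked against the target.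
Remark 3: "d-menthyl" is the (1S,2R,5S)-menthyl group of (+)-menthol; the starting acetal with this group is the commercial antipode of the more common l-menthyl compound. Names of late compounds use the target numbering above.

Step 1
Reactants: 1 5-bromo-2-methylpent-2-ene; 2 (5S)-5-(d-menthyloxy)furan-2(5H)-one
Product: 4 (4S,5S)-5-(d-menthyloxy)-4-(4-methylpent-3-enyl)dihydrofuran-2(3H)-one, via (4-methylpent-3-enyl)magnesium bromide 3 (not isolated)
Conditions: 1, Mg, THF, 25 °C; then CuI (0.2 equiv), 2, THF, −78 → −40 °C; aq. NH4Cl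
Reagents that add atoms: 5-bromo-2-methylpent-2-ene (1), CC(C)=CCCBr
Why: Copper-catalysed conjugate addition of the Grignard reagent to the γ-alkoxybutenolide (1,4-addition) should take place on the face anti to the C18 menthyloxy group and so set C11 (S).

Step 2
Reactants: 4 conjugate adduct; 5 tert-butyl bromoacetate
Product: 6 tert-butyl 2-[(3S,4S,5S)-5-(d-menthyloxy)-4-(4-methylpent-3-enyl)-2-oxotetrahydrofuran-3-yl]acetate
Conditions: LiN(i-Pr)2, THF, −78 °C; then 5, −78 → −40 °C
Reagents that add atoms: tert-butyl bromoacetate (5), CC(C)(C)OC(=O)CBr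
Why: α-Alkylation of the lithium lactone enolate with the activated bromide should occur trans to the adjacent C11 side chain (substrate-controlled alkylation of a β-substituted γ-butyrolactone), which sets C1.

Step 3
Reactants: 6 alkylated menthyloxy lactone
Product: 8 tert-butyl 2-[(3S,4S)-4-(4-methylpent-3-enyl)-2-oxotetrahydrofuran-3-yl]acetate, via hydroxy acid 7 (not isolated)
Conditions: NaBH4, KOH, EtOH–H2O, 0 → 25 °C; then aq. HCl to pH 2, 25 °C
Reagents that add atoms: water (as hydroxide), O (enters the carboxyl group of 7 and can be the oxygen kept in the lactone carbonyl)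
Why: Hydroxide opens the pseudo-ester to the formyl carboxylate, NaBH4 reduces the aldehyde at C18 before the α-centre C11 can epimerise and acidification closes the γ-lactone with release of menthol (reductive removal of the acetal auxiliary), the tert-butyl ester being inert throughout.

Step 4
Reactants: 8 γ-lactone; 9 N,O-dimethylhydroxylamine hydrochloride
Product: 11 C18 triethylsilyl ether of the C2 Weinreb amide, via hydroxy amide 10 (not isolated)
Conditions: 9, i-PrMgCl, THF, −20 °C; then Et3SiCl, imidazole, −20 → 0 °C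
Reagents that add atoms: N,O-dimethylhydroxylamine hydrochloride (9), CNOC.Cl; chlorotriethylsilane, CC[Si](Cl)(CC)CC
Why: The chloromagnesium amide opens the lactone to the Weinreb amide (Weinreb aminolysis) and the C18 alkoxide is silylated in the same flask, which prevents relactonisation and frees C2 for reduction.

Step 5
Reactants: 11 Weinreb amide
Product: 12 C2 aldehyde (tert-butyl (3S,4S)-3-formyl-8-methyl-4-(triethylsilyloxymethyl)non-7-enoate)
Conditions: i-Bu2AlH, THF, −78 °C; aq. KNaC4H4O6
Reagents that add atoms: none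
Why: i-Bu2AlH should stop at the chelated hemiaminal of the Weinreb amide and release the aldehyde on work-up, while the tert-butyl ester does not react at −78 °C (Weinreb amide reduction).

Step 6
Reactants: 12 aldehyde; 13 allenylboronic acid pinacol ester
Product: 15 (2S)-homopropargylic alcohol, via borate ester 14 (not isolated)
Conditions: 13, (S)-TRIP phosphoric acid (10 mol%; the antipode expected to direct Si-face addition), 4 Å MS, PhMe, −20 °C; aq. NaHCO3
Reagents that add atoms: allenylboronic acid pinacol ester (13), C=C=CB1OC(C)(C)C(C)(C)O1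
Why: Chiral phosphoric acid-catalysed allenylboration (SE2′ propargylation through a closed six-membered transition state) should deliver the propargyl group to the Si face of C2, where the catalyst sense reinforces the Felkin–Anh preference (C11 branch anti to the incoming carbon), so that the C2 hydroxyl is set S, syn to C9.

Step 7
Reactants: 15 homopropargylic alcohol
Product: 16 C2 tert-butyldimethylsilyl ether
Conditions: t-BuMe2SiOTf, 2,6-lutidine, CH2Cl2, −78 → 0 °C
Reagents that add atoms: tert-butyldimethylsilyl trifluoromethanesulfonate, CC(C)(C)[Si](C)(C)OS(=O)(=O)C(F)(F)F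
Why: Silyl triflate and 2,6-lutidine silylate the hindered secondary alcohol (standard silyl ether formation) before any acyl group can reach it.

Step 8
Reactants: 16 terminal alkyne
Product: 18 (E)-allylic alcohol (C6–OH), via alkenyldimethylalane 17 (not isolated)
Conditions: Me3Al, Cp2ZrCl2 (0.3 equiv), ClCH2CH2Cl, 25 °C; then n-BuLi, THF, −78 °C; (CH2O)n, −78 → 25 °C; aq. KNaC4H4O6
Reagents that add atoms: trimethylaluminium, C[Al](C)C; paraformaldehyde, C=O
Why: Zirconium-catalysed syn-carboalumination of the terminal alkyne (Negishi carboalumination) puts methyl on C4 and aluminium on C5 and the derived alanate adds to formaldehyde with retention, so the trisubstituted alkene should be E.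

Step 9
Reactants: 18 allylic alcohol
Product: 19 (E)-allylic bromide (C6–Br)
Conditions: CBr4, PPh3, 2,6-lutidine, CH2Cl2, −20 °C
Reagents that add atoms: tetrabromomethane, BrC(Br)(Br)Br
Why: The Appel reaction should convert the primary allylic alcohol into the bromide without allylic transposition.

Step 10
Reactants: 19 allylic bromide; 20 prop-2-yn-1-ol
Product: 21 skipped enyne alcohol (C7≡C8, C19–OH)
Conditions: 20, CuI (0.2 equiv), K2CO3, NaI, DMF, 25 °C
Reagents that add atoms: prop-2-yn-1-ol (20), C#CCO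
Why: The copper acetylide of propargyl alcohol should displace the primary allylic bromide at the unhindered carbon (copper-catalysed alkyne–allyl halide coupling) and leave the E alkene untouched.

Step 11
Reactants: 21 enyne alcohol
Product: 24 δ-lactone enyne alcohol (C10 carbonyl; C18–O), via silyl ester 22 (not isolated), via hydroxy acid 23 (not isolated)
Conditions: Me3SiOTf, 2,6-lutidine, CH2Cl2, 0 → 25 °C; then HF·pyridine, pyridine, THF, 0 °C; then pyridinium p-toluenesulfonate (cat.), PhMe, 40 °C
Reagents that add atoms: none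
Why: Me3SiOTf exchanges the tert-butyl ester for a silyl ester under buffered aprotic conditions that spare the alkenes, HF·pyridine then frees the acid, the C19 hydroxyl and the primary C18 hydroxyl but not the hindered secondary silyl ether, and the δ-hydroxy acid closes to the lactone (lactonisation) in which the C1 and C11 substituents are cis.

Step 12
Reactants: 24 lactone enyne alcohol
Product: 26 (Z)-iodoalkene allylic alcohol (iodine on C8 cis to C6), via alkenylstannane 25 (not isolated)
Conditions: Bu3SnH, [Cp*RuCl]4 (2.5 mol%), CH2Cl2, 25 °C; then I2, 0 °C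
Reagents that add atoms: iodine, II
Why: Hydroxyl-directed ruthenium-catalysed trans-hydrostannation should place tin on the alkyne carbon next to the free hydroxyl (C8) and hydrogen on C7 from the opposite side, and iododestannylation with retention then gives the alkenyl iodide with iodine and C6 cis.

Step 13
Reactants: 26 iodo allylic alcohol
Product: 27 (Z)-α-iodoenal
Conditions: MnO2, CH2Cl2, 25 °C
Reagents that add atoms: none
Why: MnO2 oxidises only the allylic alcohol (allylic oxidation) and gives the α-iodoenal without touching the skipped diene.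

Step 14
Reactants: 27 α-iodoenal
Product: 28 δ-lactone alkenyl iodide with C19 dimethyl acetal (ring-closure substrate)
Conditions: MeOSiMe3, Me3SiOTf (5 mol%), CH2Cl2, −78 → −30 °C; pyridine
Reagents that add atoms: methoxytrimethylsilane, CO[Si](C)(C)C
Why: Acetalisation with the silyl ether under catalytic Me3SiOTf (Noyori conditions) is aprotic and should mask the aldehyde without opening the lactone or cleaving the silyl ether.

Step 15
Reactants: 28 δ-lactone alkenyl iodide
Product: 30 trans-fused nine-six bicyclic lactone (1R,2S,9R,11S), via lithium enolate 29 (not isolated)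
Conditions: LiN(SiMe3)2 (2.2 equiv), THF, −78 °C; added over 6 h to Pd2(dba)3 (10 mol%), P(t-Bu)3 (24 mol%), PhMe (0.003 M), 50 °C; then AcOH, −78 °C
Reagents that add atoms: none
Why: Oxidative addition of the C8–I bond to zerovalent palladium, transfer of the lithium lactone enolate to palladium and C–C reductive elimination form the C8–C9 bond with retention of the alkene geometry, so that C6 and C9 end up cis on C7=C8. The closest known reaction type is the palladium-catalysed intramolecular α-alkenylation of ester and ketone enolates, which has been used for medium rings. The nine-membered carbocycle C1–C9 is closed by reductive elimination from a ten-membered palladacycle, that is by C(sp2)–C(sp3) bond formation at the α-carbon of the lactone, to which the new ring is fused at C1–C9. The new stereocentre C9 is controlled by the lactone: the C8 substituent takes the side trans to the C2-bearing group on C1, and because C9 is the only acidic centre a cis-fused portion can be corrected by reprotonation. The step needs C-alkenylation without loss of methoxide from the alkenylpalladium species and without migration of the skipped diene or of C7=C8 into conjugation; the bulky electron-rich phosphine (fast reductive elimination), high dilution and a cold acidic quench, which protonates the product enolate at C9, are meant to secure this.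

Step 16
Reactants: 30 bicyclic lactone; 9 N,O-dimethylhydroxylamine hydrochloride
Product: 32 C18 acetate of the C10 Weinreb amide, via hydroxy amide 31 (not isolated)
Conditions: 9, Me3Al, CH2Cl2, 0 → 25 °C; then Ac2O, pyridine, DMAP, 0 °C
Reagents that add atoms: N,O-dimethylhydroxylamine hydrochloride (9), CNOC.Cl; acetic anhydride, CC(=O)OC(C)=O
Why: The aluminium amide opens the lactone at C10 (Weinreb aminolysis) and the C18 aluminium alkoxide is acetylated before work-up, so that the lactone oxygen becomes the acetate and C10 the amide, with no chance of relactonisation.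

Step 17
Reactants: 32 acetoxy Weinreb amide
Product: 33 C10 aldehyde (C18 acetate; C2 silyl ether; C19 acetal)
Conditions: Cp2Zr(H)Cl (1.5 equiv), THF, 25 °C, 20 min
Reagents that add atoms: none
Why: Cp2Zr(H)Cl should reduce the tertiary amide to the aldehyde through a stable zirconium hemiaminal and leave the acetate alone (hydrozirconation-type amide reduction), the trisubstituted alkenes reacting much more slowly.

Step 18
Reactants: 33 protected dialdehyde precursor
Product: 34 CNP0284729.1 (target)
Conditions: 48% aq. HF, MeCN, 0 °C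
Reagents that add atoms: water, O
Why: Aqueous HF cleaves the silyl ether and hydrolyses the allylic dimethyl acetal in one operation (acidic global deprotection), which frees the C2 hydroxyl and the C19 enal under conditions mild enough to leave C9 untouched.

Compound list

1 | 5-bromo-2-methylpent-2-ene | CC(C)=CCCBr | starting material
2 | (5S)-5-{[(1S,2R,5S)-5-methyl-2-(propan-2-yl)cyclohexyl]oxy}furan-2(5H)-one | O=C1C=C[C@@H](O[C@H]2C[C@@H](C)CC[C@@H]2C(C)C)O1 | starting material
3 | (4-methylpent-3-en-1-yl)magnesium bromide | CC(C)=CCC[Mg]Br | intermediate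
4 | (4S,5S)-5-(d-menthyloxy)-4-(4-methylpent-3-en-1-yl)dihydrofuran-2(3H)-one | O=C1C[C@H](CCC=C(C)C)[C@@H](O[C@H]2C[C@@H](C)CC[C@@H]2C(C)C)O1 | intermediate
5 | tert-butyl bromoacetate | CC(C)(C)OC(=O)CBr | starting material
6 | tert-butyl 2-[(3S,4S,5S)-5-(d-menthyloxy)-4-(4-methylpent-3-en-1-yl)-2-oxotetrahydrofuran-3-yl]acetate | O=C1O[C@H](O[C@H]2C[C@@H](C)CC[C@@H]2C(C)C)[C@@H](CCC=C(C)C)[C@@H]1CC(=O)OC(C)(C)C | intermediate
7 | (2S,3S)-2-(2-tert-butoxy-2-oxoethyl)-3-(hydroxymethyl)-7-methyloct-6-enoic acid (formed as its carboxylate) | OC[C@@H](CCC=C(C)C)[C@@H](C(=O)O)CC(=O)OC(C)(C)C | intermediate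
8 | tert-butyl 2-[(3S,4S)-4-(4-methylpent-3-en-1-yl)-2-oxotetrahydrofuran-3-yl]acetate | O=C1OC[C@@H](CCC=C(C)C)[C@@H]1CC(=O)OC(C)(C)C | intermediate
9 | N,O-dimethylhydroxylamine hydrochloride | CNOC.Cl | starting material
10 | tert-butyl (3S,4S)-4-(hydroxymethyl)-3-[methoxy(methyl)carbamoyl]-8-methylnon-7-enoate (formed as its magnesium alkoxide) | OC[C@@H](CCC=C(C)C)[C@@H](C(=O)N(C)OC)CC(=O)OC(C)(C)C | intermediate
11 | tert-butyl (3S,4S)-3-[methoxy(methyl)carbamoyl]-8-methyl-4-{[(triethylsilyl)oxy]methyl}non-7-enoate | CC[Si](CC)(CC)OC[C@@H](CCC=C(C)C)[C@@H](C(=O)N(C)OC)CC(=O)OC(C)(C)C | intermediate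
12 | tert-butyl (3S,4S)-3-formyl-8-methyl-4-{[(triethylsilyl)oxy]methyl}non-7-enoate | CC[Si](CC)(CC)OC[C@@H](CCC=C(C)C)[C@@H](C=O)CC(=O)OC(C)(C)C | intermediate
13 | 4,4,5,5-tetramethyl-2-(propa-1,2-dien-1-yl)-1,3,2-dioxaborolane (allenylboronic acid pinacol ester) | C=C=CB1OC(C)(C)C(C)(C)O1 | starting material
14 | pinacol borate ester of alcohol 15 (boron on the C2 oxygen) | CC[Si](CC)(CC)OC[C@@H](CCC=C(C)C)[C@@H]([C@@H](OB1OC(C)(C)C(C)(C)O1)CC#C)CC(=O)OC(C)(C)C | intermediate
15 | tert-butyl (3S,4S)-3-[(1S)-1-hydroxybut-3-yn-1-yl]-8-methyl-4-{[(triethylsilyl)oxy]methyl}non-7-enoate | CC[Si](CC)(CC)OC[C@@H](CCC=C(C)C)[C@@H]([C@@H](O)CC#C)CC(=O)OC(C)(C)C | intermediate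
16 | tert-butyl (3S,4S)-3-[(1S)-1-{[tert-butyl(dimethyl)silyl]oxy}but-3-yn-1-yl]-8-methyl-4-{[(triethylsilyl)oxy]methyl}non-7-enoate | CC[Si](CC)(CC)OC[C@@H](CCC=C(C)C)[C@@H]([C@@H](O[Si](C)(C)C(C)(C)C)CC#C)CC(=O)OC(C)(C)C | intermediate
17 | (E)-alkenyldimethylalane from 16 (methyl on C4, AlMe2 on C5) | CC[Si](CC)(CC)OC[C@@H](CCC=C(C)C)[C@@H]([C@@H](O[Si](C)(C)C(C)(C)C)C/C(C)=C/[Al](C)C)CC(=O)OC(C)(C)C | intermediate
18 | tert-butyl (3S,4S)-3-[(1S,3E)-1-{[tert-butyl(dimethyl)silyl]oxy}-5-hydroxy-3-methylpent-3-en-1-yl]-8-methyl-4-{[(triethylsilyl)oxy]methyl}non-7-enoate | CC[Si](CC)(CC)OC[C@@H](CCC=C(C)C)[C@@H]([C@@H](O[Si](C)(C)C(C)(C)C)C/C(C)=C/CO)CC(=O)OC(C)(C)C | intermediate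
19 | tert-butyl (3S,4S)-3-[(1S,3E)-5-bromo-1-{[tert-butyl(dimethyl)silyl]oxy}-3-methylpent-3-en-1-yl]-8-methyl-4-{[(triethylsilyl)oxy]methyl}non-7-enoate | CC[Si](CC)(CC)OC[C@@H](CCC=C(C)C)[C@@H]([C@@H](O[Si](C)(C)C(C)(C)C)C/C(C)=C/CBr)CC(=O)OC(C)(C)C | intermediate
20 | prop-2-yn-1-ol | C#CCO | starting material
21 | tert-butyl (3S,4S)-3-[(1S,3E)-1-{[tert-butyl(dimethyl)silyl]oxy}-8-hydroxy-3-methyloct-3-en-6-yn-1-yl]-8-methyl-4-{[(triethylsilyl)oxy]methyl}non-7-enoate | CC[Si](CC)(CC)OC[C@@H](CCC=C(C)C)[C@@H]([C@@H](O[Si](C)(C)C(C)(C)C)C/C(C)=C/CC#CCO)CC(=O)OC(C)(C)C | intermediate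
22 | trimethylsilyl ester of 21 with the C19 hydroxyl as trimethylsilyl ether | CC[Si](CC)(CC)OC[C@@H](CCC=C(C)C)[C@@H]([C@@H](O[Si](C)(C)C(C)(C)C)C/C(C)=C/CC#CCO[Si](C)(C)C)CC(=O)O[Si](C)(C)C | intermediate
23 | (3S,4S)-3-[(1S,3E)-1-{[tert-butyl(dimethyl)silyl]oxy}-8-hydroxy-3-methyloct-3-en-6-yn-1-yl]-4-(hydroxymethyl)-8-methylnon-7-enoic acid | OC[C@@H](CCC=C(C)C)[C@@H]([C@@H](O[Si](C)(C)C(C)(C)C)C/C(C)=C/CC#CCO)CC(=O)O | intermediate
24 | (4S,5S)-4-[(1S,3E)-1-{[tert-butyl(dimethyl)silyl]oxy}-8-hydroxy-3-methyloct-3-en-6-yn-1-yl]-5-(4-methylpent-3-en-1-yl)tetrahydro-2H-pyran-2-one | O=C1C[C@H]([C@@H](O[Si](C)(C)C(C)(C)C)C/C(C)=C/CC#CCO)[C@H](CCC=C(C)C)CO1 | intermediate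
25 | (4S,5S)-4-[(1S,3E,6Z)-1-{[tert-butyl(dimethyl)silyl]oxy}-8-hydroxy-3-methyl-7-(tributylstannyl)octa-3,6-dien-1-yl]-5-(4-methylpent-3-en-1-yl)tetrahydro-2H-pyran-2-one | O=C1C[C@H]([C@@H](O[Si](C)(C)C(C)(C)C)C/C(C)=C/C/C=C(\[Sn](CCCC)(CCCC)CCCC)CO)[C@H](CCC=C(C)C)CO1 | intermediate
26 | (4S,5S)-4-[(1S,3E,6Z)-1-{[tert-butyl(dimethyl)silyl]oxy}-8-hydroxy-7-iodo-3-methylocta-3,6-dien-1-yl]-5-(4-methylpent-3-en-1-yl)tetrahydro-2H-pyran-2-one | O=C1C[C@H]([C@@H](O[Si](C)(C)C(C)(C)C)C/C(C)=C/C/C=C(\I)CO)[C@H](CCC=C(C)C)CO1 | intermediate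
27 | (2Z,5E,8S)-8-{[tert-butyl(dimethyl)silyl]oxy}-2-iodo-6-methyl-8-[(4S,5S)-5-(4-methylpent-3-en-1-yl)-2-oxotetrahydro-2H-pyran-4-yl]octa-2,5-dienal | O=C1C[C@H]([C@@H](O[Si](C)(C)C(C)(C)C)C/C(C)=C/C/C=C(\I)C=O)[C@H](CCC=C(C)C)CO1 | intermediate
28 | (4S,5S)-4-[(1S,3E,6Z)-1-{[tert-butyl(dimethyl)silyl]oxy}-7-iodo-8,8-dimethoxy-3-methylocta-3,6-dien-1-yl]-5-(4-methylpent-3-en-1-yl)tetrahydro-2H-pyran-2-one | O=C1C[C@H]([C@@H](O[Si](C)(C)C(C)(C)C)C/C(C)=C/C/C=C(\I)C(OC)OC)[C@H](CCC=C(C)C)CO1 | intermediate
29 | lithium enolate of 28 (O–Li on C10, C9=C10) | [Li]OC1=C[C@H]([C@@H](O[Si](C)(C)C(C)(C)C)C/C(C)=C/C/C=C(\I)C(OC)OC)[C@H](CCC=C(C)C)CO1 | intermediate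
30 | δ-lactone (C10 carbonyl, C18–O) trans-fused at C1–C9 to the cyclonona-4,7-diene ring; C2 OTBS, C4 methyl, C8 dimethoxymethyl, C11 4-methylpent-3-enyl; 1R,2S,9R,11S; 4E; C6 and C9 cis on C7=C8 | O=C1OC[C@@H](CCC=C(C)C)[C@H]2[C@@H](O[Si](C)(C)C(C)(C)C)C/C(C)=C/C/C=C(/C(OC)OC)[C@@H]21 | intermediate
31 | ring-opened hydroxy Weinreb amide of 30 (C10 N-methoxy-N-methylamide, C18–OH; formed as its aluminium alkoxide); 1R,2S,9R,11S | OC[C@@H](CCC=C(C)C)[C@H]1[C@@H](O[Si](C)(C)C(C)(C)C)C/C(C)=C/C/C=C(/C(OC)OC)[C@@H]1C(=O)N(C)OC | intermediate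
32 | C18 acetate of 31; 1R,2S,9R,11S | CC(=O)OC[C@@H](CCC=C(C)C)[C@H]1[C@@H](O[Si](C)(C)C(C)(C)C)C/C(C)=C/C/C=C(/C(OC)OC)[C@@H]1C(=O)N(C)OC | intermediate
33 | C10 aldehyde with C18 acetate, C2 OTBS and C19 dimethyl acetal; 1R,2S,9R,11S | CC(=O)OC[C@@H](CCC=C(C)C)[C@H]1[C@@H](O[Si](C)(C)C(C)(C)C)C/C(C)=C/C/C=C(/C(OC)OC)[C@@H]1C=O | intermediate
34 | CNP0284729.1: (2S)-2-[(1R,2S,9R)-8,9-diformyl-2-hydroxy-4-methylcyclonona-4,7-dien-1-yl]-6-methylhept-5-en-1-yl acetate (4E; C6 and C9 cis on C7=C8; ring locants as in the overview) | CC(=O)OC[C@@H](CCC=C(C)C)[C@H]1[C@@H](O)C/C(C)=C/C/C=C(/C=O)[C@@H]1C=O | target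

Total step count: 18. Longest linear sequence: 18 steps (from 1 and 2 to 34; the route is linear).

Steps most likely to fail

Step 15. The ring closure may lose to intermolecular coupling, to protodeiodination or to elimination of methoxide from the alkenylpalladium intermediate, and protonation of the product enolate may give the cis-fused or the conjugated isomer. The fallback closes the nine-membered ring by olefin metathesis at C7=C8 instead. It sets out from bromide 19: Stille coupling with tributyl(vinyl)stannane (Pd2(dba)3, AsPh3, THF) should give the vinyl-terminated triene ester F1. Silyl-ester exchange, desilylation and lactonisation as in step 11 should give the vinyl-terminated δ-lactone F2. Intermolecular palladium-catalysed α-alkenylation of its lithium enolate with 2-bromo-3,3-dimethoxyprop-1-ene (LiN(SiMe3)2, Pd2(dba)3, P(t-Bu)3; new group trans to the C1 substituent) should give the diene lactone F3. Ring-closing metathesis of F3 with the second-generation Grubbs catalyst (H2IMes)(PCy3)Cl2Ru=CHPh in dilute PhMe should then form C7=C8 with loss of ethene, the ring size enforcing the in-ring cis geometry, and the route is rejoined at 30.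

Step 16. Attack at the hindered C10 carbonyl may stall, enolisation at C9 may erode the trans ring fusion, or incomplete acetylation may allow relactonisation; the amide may also resist clean mono-reduction in step 17. The fallback changes the acyl handle and sets out from 30. Me2AlSEt (from Me3Al and EtSH, CH2Cl2, 0 °C) should open the lactone to the hydroxy thioester F4, which is acetylated in the same flask (Ac2O, pyridine, DMAP) to the acetoxy thioester F5. Fukuyama reduction (Et3SiH, Pd on CaCO3 poisoned with Pb, acetone) should then give the aldehyde directly, so that the route is rejoined at 33.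

Step 6. Facial selectivity may be poor if catalyst control and substrate bias do not reinforce each other, and the α-branched aldehyde may epimerise at C1 before it reacts. The fallback avoids the aldehyde and sets C2 by ketone reduction. It sets out from 11: addition of LiCH2C≡CSiMe3 (from 1-trimethylsilylpropyne and n-BuLi, THF, −78 °C) should give the β,γ-alkynyl ketone F6. Corey–Bakshi–Shibata reduction with the (R)-2-methyl-oxazaborolidine and BH3·SMe2 at −40 °C, the branched C1 side acting as the large group, should give the (S)-alcohol F7. K2CO3 in MeOH removes the alkynylsilane and the route is rejoined at 15.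

Further compounds

F1 | step 15 | tert-butyl (3S,4S)-3-[(1S,3E)-1-{[tert-butyl(dimethyl)silyl]oxy}-3-methylhepta-3,6-dien-1-yl]-8-methyl-4-{[(triethylsilyl)oxy]methyl}non-7-enoate | CC[Si](CC)(CC)OC[C@@H](CCC=C(C)C)[C@@H]([C@@H](O[Si](C)(C)C(C)(C)C)C/C(C)=C/CC=C)CC(=O)OC(C)(C)C
F2 | step 15 | (4S,5S)-4-[(1S,3E)-1-{[tert-butyl(dimethyl)silyl]oxy}-3-methylhepta-3,6-dien-1-yl]-5-(4-methylpent-3-en-1-yl)tetrahydro-2H-pyran-2-one | O=C1C[C@H]([C@@H](O[Si](C)(C)C(C)(C)C)C/C(C)=C/CC=C)[C@H](CCC=C(C)C)CO1
F3 | step 15 | (3R,4R,5S)-4-[(1S,3E)-1-{[tert-butyl(dimethyl)silyl]oxy}-3-methylhepta-3,6-dien-1-yl]-3-(3,3-dimethoxyprop-1-en-2-yl)-5-(4-methylpent-3-en-1-yl)tetrahydro-2H-pyran-2-one | O=C1OC[C@@H](CCC=C(C)C)[C@@H]([C@@H](O[Si](C)(C)C(C)(C)C)C/C(C)=C/CC=C)[C@@H]1C(=C)C(OC)OC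
F4 | step 16 | ring-opened S-ethyl thioester of 30 (C10 thioester, C18–OH); 1R,2S,9R,11S | OC[C@@H](CCC=C(C)C)[C@H]1[C@@H](O[Si](C)(C)C(C)(C)C)C/C(C)=C/C/C=C(/C(OC)OC)[C@@H]1C(=O)SCC
F5 | step 16 | C18 acetate of F4; 1R,2S,9R,11S | CC(=O)OC[C@@H](CCC=C(C)C)[C@H]1[C@@H](O[Si](C)(C)C(C)(C)C)C/C(C)=C/C/C=C(/C(OC)OC)[C@@H]1C(=O)SCC
F6 | step 6 | tert-butyl (3S,4S)-8-methyl-4-{[(triethylsilyl)oxy]methyl}-3-[4-(trimethylsilyl)but-3-ynoyl]non-7-enoate | CC[Si](CC)(CC)OC[C@@H](CCC=C(C)C)[C@@H](C(=O)CC#C[Si](C)(C)C)CC(=O)OC(C)(C)C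
F7 | step 6 | tert-butyl (3S,4S)-3-[(1S)-1-hydroxy-4-(trimethylsilyl)but-3-yn-1-yl]-8-methyl-4-{[(triethylsilyl)oxy]methyl}non-7-enoate | CC[Si](CC)(CC)OC[C@@H](CCC=C(C)C)[C@@H]([C@@H](O)CC#C[Si](C)(C)C)CC(=O)OC(C)(C)C
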